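**Retrosynthetic overview**

1. (6S,6'S)-ε-Carotene is cut at C11=C12 and C11'=C12' into two identical (6S)-C15 phosphonium ylides and 2,7-dimethylocta-2,4,6-trienedial (double Wittig, last step).
2. The C15 salt comes from dienyl acetate 12. Acetate 12 is made in one operation from the acyclic, achiral iodo-tetraene 11 by an enantioselective alkenylpalladium cyclisation with acetate capture, which forms the ring bond C5–C6, the stereocentre C6, the 7E,9E-diene and the oxygen handle at C11.
3. Enabling feature: C6 is a doubly allylic methine between the ring alkene carbon C5 and the chain C7=C8–C9(Me)=C10–C11. When a C5-alkenylpalladium adds to C6 of a conjugated triene, the five sp2 carbons C7–C11 hold palladium as an η3-pentadienyl unit, so β-hydride loss is suppressed and the nucleophile enters at C11.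
4. Compound 11 is assembled around the quaternary carbon C1 from isobutyraldehyde and acrylonitrile, by an HWE reaction (C6=C7) and an iodo-Wittig reaction (Z-C4=C5–I).
5. Ring order: the six-membered end-group ring C1–C6 is the only ring type; it is closed in step 7 on one batch that serves both halves, and no ring is formed afterwards.

Key step: step 7

Remark: carotenoid numbering is used for positions (ring C1–C6 with the gem-dimethyl carbon C1, ring alkene C4=C5, stereocentre C6, chain from C7); compounds 5–11 may carry a minor Z isomer at the methyl-bearing double bond (carotenoid C8=C9), which is tolerated because this bond becomes the C8–C9 single bond in step 7, where the new C7=C8 and C9=C10 bonds are set through equilibrating η3-allylpalladium intermediates, and steps 8 and 9 equilibrate the chain geometry again; the SMILES show the E isomers.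

**Route**

Step 1
Reactants: 1 isobutyraldehyde; 2 acrylonitrile
Product: 3 4,4-dimethyl-5-oxopentanenitrile
Conditions: aq. NaOH (5 mol %), neat, 60–70 °C
Reagents that add atoms: none
Why: Base-catalysed Michael addition (cyanoethylation), in which the single α-hydrogen of 1 allows only one addition and installs the quaternary gem-dimethyl carbon C1 with its two arms differentiated as aldehyde and nitrile; no stereocentre is formed.

Step 2
Reactants: 4 3-methylpenta-1,4-dien-3-ol
Product: 5 (3E)-5-bromo-3-methylpenta-1,3-diene
Conditions: PBr3 (0.4 equiv), pyridine (cat.), Et2O, −10 °C→0 °C, used crude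
Reagents that add atoms: phosphorus tribromide, BrP(Br)Br
Why: Bromination of a tertiary bis-allylic alcohol with PBr3 should proceed with allylic transposition (SN2′ or ion-pair pathway) to the more stable conjugated primary bromide.

Step 3
Reactants: 5 (3E)-5-bromo-3-methylpenta-1,3-diene
Product: 6 diethyl [(2E)-3-methylpenta-2,4-dien-1-yl]phosphonate
Conditions: P(OEt)3 (1.2 equiv), neat, 110 °C, EtBr distilled off
Reagents that add atoms: triethyl phosphite, CCOP(OCC)OCC
Why: Michaelis–Arbuzov reaction of a primary allylic bromide, in which attack at either end of the symmetrical 3-methylpentadienyl unit leads to the same phosphonate.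

Step 4
Reactants: 3 4,4-dimethyl-5-oxopentanenitrile; 6 diethyl [(2E)-3-methylpenta-2,4-dien-1-yl]phosphonate
Product: 8 (5E,7E)-4,4,8-trimethyldeca-5,7,9-trienenitrile, via lithiated phosphonate 7 (not isolated)
Conditions: 6, n-BuLi, THF, −78 °C; then 3, DMPU, −78 °C→rt
Reagents that add atoms: none
Why: Horner–Wadsworth–Emmons olefination with a lithiated allylic phosphonate, in which the non-enolisable α-quaternary aldehyde reacts at the α-carbon of the anion and the bulky partners should favour the E alkene (future C6=C7), while the nitrile is not attacked at −78 °C.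

Step 5
Reactants: 8 (5E,7E)-4,4,8-trimethyldeca-5,7,9-trienenitrile
Product: 10 (5E,7E)-4,4,8-trimethyldeca-5,7,9-trienal, via aluminium aldimine 9 (not isolated)
Conditions: iBu2AlH (1.2 equiv), toluene, −78 °C; then aq. AcOH/potassium sodium tartrate, 0 °C
Reagents that add atoms: water, O
Why: Partial reduction of a nitrile with iBu2AlH stops at the N-aluminio aldimine, which is hydrolysed on work-up to the aldehyde, and the triene is inert to the hydride at −78 °C.

Step 6
Reactants: 10 (5E,7E)-4,4,8-trimethyldeca-5,7,9-trienal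
Product: 11 (2Z,7E,9E)-2-iodo-6,6,10-trimethyldodeca-2,7,9,11-tetraene
Conditions: EtPPh3I, n-BuLi, THF, 0 °C; I2, −78 °C; NaN(SiMe3)2, −20 °C; then 10, −78 °C→−20 °C
Reagents that add atoms: ethyltriphenylphosphonium iodide, CC[P+](c1ccccc1)(c1ccccc1)c1ccccc1.[I-]; iodine, II
Why: Stork–Zhao-type Wittig olefination with the α-iodo ylide Ph3P=C(I)CH3 should give the (Z)-2-iodo-2-alkene under kinetic control, which places iodine cis to the chain so that C4=C5 can later lie inside the six-membered ring.

Step 7
Reactants: 11 (2Z,7E,9E)-2-iodo-6,6,10-trimethyldodeca-2,7,9,11-tetraene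
Product: 12 (2E,4E)-3-methyl-5-[(1S)-2,6,6-trimethylcyclohex-2-en-1-yl]penta-2,4-dien-1-yl acetate
Conditions: Pd2(dba)3·CHCl3 (2.5 mol %), (R)-BINAP (6 mol %), AgOAc (2.0 equiv), DMSO, 0.02 M, 40 °C, dark
Reagents that add atoms: silver acetate, CC(=O)[O-].[Ag+]
Why: Proposed new method: oxidative addition of the (Z)-alkenyl iodide to zerovalent palladium (retention of geometry), iodide abstraction by AgOAc and migratory insertion of the cationic (BINAP)Pd–alkenyl into the nearer E-alkene of the triene form the C5–C6 bond and place palladium on C7, where it is held at once as an η3-pentadienyl complex spread over C7–C11; acetate then attacks the unhindered terminus C11 and releases zerovalent palladium. The closest known reaction type is the asymmetric intramolecular Heck insertion of an alkenylpalladium into a 1,3-diene followed by acetate capture of the η3-allyl (Heck/Tsuji–Trost cascade with BINAP); the use of a 1,3,5-triene with capture at the remote end is the new element. The end-group ring closes in the 6-exo-trig mode, helped by the gem-dimethyl group, whereas 7-endo closure or insertion into the two distal alkenes would need larger rings. The stereocentre C6 is set in the enantio-determining insertion by the C2-symmetric bisphosphine, which distinguishes the two faces of the E-1,2-disubstituted alkene; (R)-BINAP is proposed and its antipode is used instead if the first run should give the 6R series. The step needs the alkylpalladium not to lose the C6 hydrogen, which the immediate η3-coordination and the bidentate ligand secure, and it needs capture at C11, which is favoured by the hindrance at C7 and C9, by the conjugated diene formed and by the reversibility of allylic acetate formation, while a C9 acetate would still converge on 13 in step 8.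

Step 8
Reactants: 12 (2E,4E)-3-methyl-5-[(1S)-2,6,6-trimethylcyclohex-2-en-1-yl]penta-2,4-dien-1-yl acetate
Product: 13 [(2E,4E)-3-methyl-5-[(1S)-2,6,6-trimethylcyclohex-2-en-1-yl]penta-2,4-dien-1-yl]triphenylphosphonium bromide
Conditions: PPh3·HBr (1.05 equiv), MeOH, 0 °C→rt, dark; crystallisation from EtOAc
Reagents that add atoms: triphenylphosphine hydrobromide, [Br-].c1ccc(cc1)[PH+](c1ccccc1)c1ccccc1
Why: Allylic phosphonium salt formation by SN1-type ionisation of the dienyl acetate to the pentadienyl cation and capture by PPh3 at the primary terminus, a standard way to C15 end-group Wittig salts that should leave C6 and the ring alkene untouched at room temperature.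

Step 9
Reactants: 13 [(2E,4E)-3-methyl-5-[(1S)-2,6,6-trimethylcyclohex-2-en-1-yl]penta-2,4-dien-1-yl]triphenylphosphonium bromide (2.2 equiv); 14 (2E,4E,6E)-2,7-dimethylocta-2,4,6-trienedial
Product: 17 (6S,6'S)-epsilon-carotene, via C15 ylide 15 (not isolated), via C25 apo-aldehyde 16 (not isolated)
Conditions: NaOMe, MeOH/CH2Cl2, 0 °C→rt; then n-heptane, reflux, crystallisation
Reagents that add atoms: none
Why: Two-fold Wittig olefination (C15 + C10 + C15) forms C11=C12 and C11'=C12', and the Z isomers formed should be converted by thermal isomerisation into the all-E polyene, which should crystallise; C6 and C6' are not involved.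

**Compound list**

1 | isobutyraldehyde | CC(C)C=O | starting material
2 | acrylonitrile | C=CC#N | starting material
3 | 4,4-dimethyl-5-oxopentanenitrile | N#CCCC(C)(C)C=O | intermediate
4 | 3-methylpenta-1,4-dien-3-ol | C=CC(C)(O)C=C | starting material
5 | (3E)-5-bromo-3-methylpenta-1,3-diene | BrC/C=C(C)/C=C | intermediate
6 | diethyl [(2E)-3-methylpenta-2,4-dien-1-yl]phosphonate | CCOP(=O)(OCC)C/C=C(C)/C=C | intermediate
7 | lithium 1-(diethoxyphosphoryl)-3-methylpenta-2,4-dien-1-ide (lithiated phosphonate) | [Li+].CCOP(=O)(OCC)[CH-]/C=C(C)/C=C | intermediate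
8 | (5E,7E)-4,4,8-trimethyldeca-5,7,9-trienenitrile | N#CCCC(C)(C)/C=C/C=C(C)/C=C | intermediate
9 | N-(diisobutylalumanyl) imine of (5E,7E)-4,4,8-trimethyldeca-5,7,9-trienal (aluminium aldimine) | CC(C)C[Al](CC(C)C)N=CCCC(C)(C)/C=C/C=C(C)/C=C | intermediate
10 | (5E,7E)-4,4,8-trimethyldeca-5,7,9-trienal | O=CCCC(C)(C)/C=C/C=C(C)/C=C | intermediate
11 | (2Z,7E,9E)-2-iodo-6,6,10-trimethyldodeca-2,7,9,11-tetraene | C/C(I)=C/CCC(C)(C)/C=C/C=C(C)/C=C | intermediate
12 | (2E,4E)-3-methyl-5-[(1S)-2,6,6-trimethylcyclohex-2-en-1-yl]penta-2,4-dien-1-yl acetate | CC1=CCCC(C)(C)[C@@H]1/C=C/C(C)=C/COC(C)=O | intermediate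
13 | [(2E,4E)-3-methyl-5-[(1S)-2,6,6-trimethylcyclohex-2-en-1-yl]penta-2,4-dien-1-yl]triphenylphosphonium bromide | CC1=CCCC(C)(C)[C@@H]1/C=C/C(C)=C/C[P+](c1ccccc1)(c1ccccc1)c1ccccc1.[Br-] | intermediate
14 | (2E,4E,6E)-2,7-dimethylocta-2,4,6-trienedial | O=C/C(C)=C/C=C/C=C(C)/C=O | starting material
15 | [(2E,4E)-3-methyl-5-[(1S)-2,6,6-trimethylcyclohex-2-en-1-yl]penta-2,4-dien-1-ylidene]triphenylphosphorane (C15 ylide) | CC1=CCCC(C)(C)[C@@H]1/C=C/C(C)=C/C=P(c1ccccc1)(c1ccccc1)c1ccccc1 | intermediate
16 | (6S)-12'-apo-epsilon-caroten-12'-al (C25 apo-aldehyde, all-E) | CC1=CCCC(C)(C)[C@@H]1/C=C/C(C)=C/C=C/C(C)=C/C=C/C=C(C)/C=O | intermediate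
17 | (6S,6'S)-epsilon-carotene | CC1=CCCC(C)(C)[C@@H]1/C=C/C(C)=C/C=C/C(C)=C/C=C/C=C(C)/C=C/C=C(C)/C=C/[C@@H]1C(C)=CCCC1(C)C | target

**Step count and risks**

Total step count: 9. Longest linear sequence: 8 steps (steps 2, 3, 4, 5, 6, 7, 8 and 9, starting from 3-methylpenta-1,4-dien-3-ol 4); step 1 prepares aldehyde 3, which joins this sequence in step 4.

Steps most likely to fail:

Step 7 (Proposed new method). What may go wrong: poor enantiofacial discrimination in the insertion, acetate capture of the pentadienylpalladium at the wrong carbon, β-hydride loss toward C6, or oligomerisation through the terminal vinyl group. The fallback returns to the 1,3-diene substrate class on which the Heck/η3-allyl acetate capture is established and then uses the standard ketone-based access to the C15 salt. It sets out from 3. Michaelis–Arbuzov reaction of (2E)-1-bromobut-2-ene with P(OEt)3 should give diethyl [(2E)-but-2-en-1-yl]phosphonate F1. HWE reaction of 3 with lithiated F1 (n-BuLi, THF, DMPU, −78 °C→rt) should give (5E,7E)-4,4-dimethylnona-5,7-dienenitrile F2. Reduction with iBu2AlH should give (5E,7E)-4,4-dimethylnona-5,7-dienal F3. The iodo-Wittig reaction of step 6 should give (2Z,7E,9E)-2-iodo-6,6-dimethylundeca-2,7,9-triene F4. Cyclisation with Pd2(dba)3·CHCl3, BINAP and AgOAc, with acetate capture at C9, should give (3E)-4-[(1S)-2,6,6-trimethylcyclohex-2-en-1-yl]but-3-en-2-yl acetate F5 as C9 epimers. Methanolysis with K2CO3 in MeOH should give (3E)-4-[(1S)-2,6,6-trimethylcyclohex-2-en-1-yl]but-3-en-2-ol F6. Oxidation with MnO2 should give (S)-alpha-ionone F7. Addition of CH2=CHMgBr should give (1E)-3-methyl-1-[(1S)-2,6,6-trimethylcyclohex-2-en-1-yl]penta-1,4-dien-3-ol F8. Treatment of F8 with PPh3·HBr in MeOH comes back to the route at 13.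

Step 6. What may go wrong: erosion of Z selectivity, dehydroiodination of the product by excess base, or iodination of the triene by residual iodine. The fallback builds the halo-alkene by cross-coupling instead of olefination and sets out from 10. Ramirez dibromo-olefination (CBr4, PPh3, Et3N, CH2Cl2, 0 °C) should give (6E,8E)-1,1-dibromo-5,5,9-trimethylundeca-1,6,8,10-tetraene F9. Trans-selective Negishi monomethylation (MeZnCl, PdCl2(DPEphos), THF) replaces the bromine trans to the chain and should give (2Z,7E,9E)-2-bromo-6,6,10-trimethyldodeca-2,7,9,11-tetraene F10. F10 is taken through the conditions of step 7 in place of 11, at a somewhat higher temperature, and comes back to the route at 12.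

Step 8. What may go wrong: acid-promoted migration of the ring double bond into conjugation with loss of the C6 stereocentre, or elimination from the pentadienyl cation. The fallback reverses the polarity of the final Wittig reaction so that the chiral fragment never meets acid; it sets out from 12 and 14. Methanolysis of 12 (K2CO3, MeOH) should give (2E,4E)-3-methyl-5-[(1S)-2,6,6-trimethylcyclohex-2-en-1-yl]penta-2,4-dien-1-ol F11. Oxidation with MnO2 should give (2E,4E)-3-methyl-5-[(1S)-2,6,6-trimethylcyclohex-2-en-1-yl]penta-2,4-dienal F12. Dialdehyde 14 is reduced with NaBH4 to (2E,4E,6E)-2,7-dimethylocta-2,4,6-triene-1,8-diol F13 and converted with PPh3·HBr into [(2E,4E,6E)-2,7-dimethylocta-2,4,6-triene-1,8-diyl]bis(triphenylphosphonium) dibromide F14. Double Wittig reaction of F14 with two equivalents of F12 (NaOMe, MeOH/CH2Cl2, then isomerisation in hot heptane) comes back to the route at 17.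

**Further compounds**

F1 | step 7 | diethyl [(2E)-but-2-en-1-yl]phosphonate | CCOP(=O)(OCC)C/C=C/C
F2 | step 7 | (5E,7E)-4,4-dimethylnona-5,7-dienenitrile | N#CCCC(C)(C)/C=C/C=C/C
F3 | step 7 | (5E,7E)-4,4-dimethylnona-5,7-dienal | O=CCCC(C)(C)/C=C/C=C/C
F4 | step 7 | (2Z,7E,9E)-2-iodo-6,6-dimethylundeca-2,7,9-triene | C/C(I)=C/CCC(C)(C)/C=C/C=C/C
F5 | step 7 | (3E)-4-[(1S)-2,6,6-trimethylcyclohex-2-en-1-yl]but-3-en-2-yl acetate | CC1=CCCC(C)(C)[C@@H]1/C=C/C(C)OC(C)=O
F6 | step 7 | (3E)-4-[(1S)-2,6,6-trimethylcyclohex-2-en-1-yl]but-3-en-2-ol | CC1=CCCC(C)(C)[C@@H]1/C=C/C(C)O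
F7 | step 7 | (S)-alpha-ionone | CC1=CCCC(C)(C)[C@@H]1/C=C/C(C)=O
F8 | step 7 | (1E)-3-methyl-1-[(1S)-2,6,6-trimethylcyclohex-2-en-1-yl]penta-1,4-dien-3-ol | CC1=CCCC(C)(C)[C@@H]1/C=C/C(C)(O)C=C
F9 | step 6 | (6E,8E)-1,1-dibromo-5,5,9-trimethylundeca-1,6,8,10-tetraene | BrC(Br)=CCCC(C)(C)/C=C/C=C(C)/C=C
F10 | step 6 | (2Z,7E,9E)-2-bromo-6,6,10-trimethyldodeca-2,7,9,11-tetraene | C/C(Br)=C/CCC(C)(C)/C=C/C=C(C)/C=C
F11 | step 8 | (2E,4E)-3-methyl-5-[(1S)-2,6,6-trimethylcyclohex-2-en-1-yl]penta-2,4-dien-1-ol | CC1=CCCC(C)(C)[C@@H]1/C=C/C(C)=C/CO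
F12 | step 8 | (2E,4E)-3-methyl-5-[(1S)-2,6,6-trimethylcyclohex-2-en-1-yl]penta-2,4-dienal | CC1=CCCC(C)(C)[C@@H]1/C=C/C(C)=C/C=O
F13 | step 8 | (2E,4E,6E)-2,7-dimethylocta-2,4,6-triene-1,8-diol | OC/C(C)=C/C=C/C=C(C)/CO
F14 | step 8 | [(2E,4E,6E)-2,7-dimethylocta-2,4,6-triene-1,8-diyl]bis(triphenylphosphonium) dibromide | c1ccccc1[P+](c1ccccc1)(c1ccccc1)C/C(C)=C/C=C/C=C(C)/C[P+](c1ccccc1)(c1ccccc1)c1ccccc1.[Br-].[Br-]
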